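**Retrosynthetic overview**
1. Target 23 ⇐ 22 ⇐ 20 ⇐ 19: only late adjustments (silyl enol ether → enone, CHO → CO2Me, desilylation).
2. 19 ⇐ 18: rings A and B close together in one intramolecular Diels–Alder reaction of an acyclic 2-silyloxydiene/(E)-2-methyl enal (C-3–C-4 and C-5–C-10 bonds), the face chosen by a chiral oxazaborolidinium catalyst; this sets C-4 and C-5.
3. 18 ⇐ 13: enone by cross-metathesis, silyl dienol ether, two-carbon aldehyde extension, Wittig enal.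
4. 13 ⇐ 9: C-8 and C-9 by an enantioselective Ireland–Claisen rearrangement of a geranyl-type propanoate.
5. 9 ⇐ 1: (R)-citronellol supplies C-13; ozonolysis, alkyne, zirconium-catalysed carboalumination.

Assumption: for the two chiral boron controllers (steps 6 and 13) the enantiomer named is the one the accepted transition-state models predict for the product shown; the antipode of each is equally available.

Numbering used in the text: C-1 to C-10 are the decalin carbons (C-4 carries the ester carbon C-18 and methyl C-19; C-5 and C-10 are the ring-fusion atoms; C-8 and C-9 carry methyls C-17 and C-20), C-11 to C-15 the side chain, C-16 its methyl.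

**Route**

Step 1
Reactants: 1 (R)-citronellol
Product: 2 tert-butyl{[(3R)-3,7-dimethyloct-6-en-1-yl]oxy}dimethylsilane
Conditions: TBSCl, imidazole, DMF, 0 °C to rt
Reagents that add atoms: tert-butyldimethylsilyl chloride, CC(C)(C)[Si](C)(C)Cl
Why: Standard silyl ether formation protects the primary alcohol for the organometallic and hydride steps; C-13 comes from the chiral pool and is not touched.

Step 2
Reactants: 2 tert-butyl{[(3R)-3,7-dimethyloct-6-en-1-yl]oxy}dimethylsilane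
Product: 4 (4R)-6-[(tert-butyldimethylsilyl)oxy]-4-methylhexanal, via ozonide 3 (not isolated)
Conditions: O3, CH2Cl2, −78 °C; then Me2S, −78 °C to rt
Reagents that add atoms: ozone, [O-][O+]=O
Why: Ozonolysis with reductive work-up cleaves the trisubstituted alkene to the aldehyde whose carbonyl carbon becomes C-9; no stereocentre is involved.

Step 3
Reactants: 4 (4R)-6-[(tert-butyldimethylsilyl)oxy]-4-methylhexanal
Product: 5 tert-butyldimethyl{[(3R)-3-methylhept-6-yn-1-yl]oxy}silane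
Conditions: dimethyl (1-diazo-2-oxopropyl)phosphonate, K2CO3, MeOH, 0 °C to rt
Reagents that add atoms: dimethyl (1-diazo-2-oxopropyl)phosphonate, COP(=O)(OC)C(=[N+]=[N-])C(C)=O
Why: Seyferth–Gilbert homologation in the Ohira–Bestmann form turns the unbranched aldehyde into the terminal alkyne (C-9≡C-10) under mild base that leaves the remote stereocentre alone.

Step 4
Reactants: 5 tert-butyldimethyl{[(3R)-3-methylhept-6-yn-1-yl]oxy}silane
Product: 8 (2E,6R)-8-[(tert-butyldimethylsilyl)oxy]-3,6-dimethyloct-2-en-1-ol, via alkenylalane 6 (not isolated), via aluminate 7 (not isolated)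
Conditions: Me3Al, Cp2ZrCl2 (20 mol %), CH2Cl2, rt; then n-BuLi, −78 °C; (CH2O)n, THF, rt
Reagents that add atoms: trimethylaluminium, C[Al](C)C; formaldehyde, C=O
Why: Negishi zirconium-catalysed carboalumination adds Me and Al syn across the alkyne (Me to the internal carbon), and the aluminate attacks formaldehyde with retention, so only the (E)-trisubstituted allylic alcohol forms; no new stereocentre.

Step 5
Reactants: 8 (2E,6R)-8-[(tert-butyldimethylsilyl)oxy]-3,6-dimethyloct-2-en-1-ol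
Product: 9 (2E,6R)-8-[(tert-butyldimethylsilyl)oxy]-3,6-dimethyloct-2-en-1-yl propanoate
Conditions: EtCOCl, pyridine, DMAP (cat.), CH2Cl2, 0 °C
Reagents that add atoms: propanoyl chloride, CCC(=O)Cl
Why: Simple acylation gives the allyl ester needed for the sigmatropic step.

Step 6
Reactants: 9 (2E,6R)-8-[(tert-butyldimethylsilyl)oxy]-3,6-dimethyloct-2-en-1-yl propanoate
Product: 11 (2S,3R,6R)-8-[(tert-butyldimethylsilyl)oxy]-3-ethenyl-2,3,6-trimethyloctanoic acid, via boron ketene acetal 10 (not isolated)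
Conditions: (S,S)-2-bromo-4,5-diphenyl-1,3-bis(p-tolylsulfonyl)-1,3,2-diazaborolidine (1.3 equiv), i-Pr2NEt, CH2Cl2, −78 °C; then −20 to 4 °C; aqueous work-up
Reagents that add atoms: none
Why: Enantioselective Ireland–Claisen rearrangement: the Z(O)-boron ketene acetal (methyl cis to O–B) and the (E)-alkene react through a chair in which the C-8 methyl and the C-9 chain are equatorial and the C-9 methyl axial, which fixes the C-8/C-9 relationship (C-17 and C-20 syn), while the chiral diazaborolidine selects the chair that gives 2S,3R.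

Step 7
Reactants: 11 (2S,3R,6R)-8-[(tert-butyldimethylsilyl)oxy]-3-ethenyl-2,3,6-trimethyloctanoic acid
Product: 12 (2S,3R,6R)-8-[(tert-butyldimethylsilyl)oxy]-3-ethenyl-2,3,6-trimethyloctan-1-ol
Conditions: LiAlH4, Et2O, 0 °C to rt
Reagents that add atoms: none
Why: Hydride reduction of the acid gives the primary alcohol (C-7) without touching the vinyl group, the silyl ether or the stereocentres.

Step 8
Reactants: 12 (2S,3R,6R)-8-[(tert-butyldimethylsilyl)oxy]-3-ethenyl-2,3,6-trimethyloctan-1-ol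
Product: 13 tert-butyl{[(3R,6R,7S)-6-ethenyl-8-iodo-3,6,7-trimethyloctyl]oxy}dimethylsilane
Conditions: I2, PPh3, imidazole, CH2Cl2, 0 °C to rt
Reagents that add atoms: iodine, II
Why: Appel-type iodination converts the primary alcohol into the iodide by SN2 at C-7, a carbon that is not stereogenic.

Step 9
Reactants: 13 tert-butyl{[(3R,6R,7S)-6-ethenyl-8-iodo-3,6,7-trimethyloctyl]oxy}dimethylsilane
Product: 14 (3E,5R,6S)-5-{(3R)-5-[(tert-butyldimethylsilyl)oxy]-3-methylpentyl}-7-iodo-5,6-dimethylhept-3-en-2-one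
Conditions: but-3-en-2-one (8 equiv), second-generation Hoveyda–Grubbs catalyst (10 mol %), toluene, 70 °C
Reagents that add atoms: but-3-en-2-one, CC(=O)C=C
Why: Olefin cross-metathesis of the only alkene in 13 (a vinyl group on a quaternary carbon that cannot homodimerise) with an excess of the enone partner gives the (E)-enone (C-10=C-1–C-2).

Step 10
Reactants: 14 (3E,5R,6S)-5-{(3R)-5-[(tert-butyldimethylsilyl)oxy]-3-methylpentyl}-7-iodo-5,6-dimethylhept-3-en-2-one
Product: 15 (3E,5R,6S)-5-{(3R)-5-[(tert-butyldimethylsilyl)oxy]-3-methylpentyl}-7-iodo-5,6-dimethyl-2-[(triisopropylsilyl)oxy]hepta-1,3-diene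
Conditions: i-Pr3SiOTf, Et3N, CH2Cl2, −78 to 0 °C
Reagents that add atoms: triisopropylsilyl trifluoromethanesulfonate, CC(C)[Si](C(C)C)(C(C)C)OS(=O)(=O)C(F)(F)F
Why: Soft enolisation can only occur at the methyl group (C-9 is quaternary), so the cross-conjugated 2-silyloxydiene forms as a single regioisomer; it is made now, before any aldehyde is present.

Step 11
Reactants: 15 (3E,5R,6S)-5-{(3R)-5-[(tert-butyldimethylsilyl)oxy]-3-methylpentyl}-7-iodo-5,6-dimethyl-2-[(triisopropylsilyl)oxy]hepta-1,3-diene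
Product: 17 (4R,5S,6E)-5-{(3R)-5-[(tert-butyldimethylsilyl)oxy]-3-methylpentyl}-4,5-dimethyl-8-[(triisopropylsilyl)oxy]nona-6,8-dienal, via imine 16 (not isolated)
Conditions: N-ethylidenecyclohexanamine, LiN(i-Pr)2, THF, −78 to 0 °C; then 15, DMPU, −78 to −10 °C; then AcOH/NaOAc buffer (pH 4.5), pentane, 0 °C
Reagents that add atoms: N-ethylidenecyclohexanamine, CC=NC1CCCCC1; water, O
Why: Stork metalloenamine alkylation: the lithiated aldimine displaces the primary iodide and buffered hydrolysis releases the aldehyde two carbons longer (C-6, C-5) without cleaving the triisopropylsilyl dienol ether; no stereocentre is affected.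

Step 12
Reactants: 17 (4R,5S,6E)-5-{(3R)-5-[(tert-butyldimethylsilyl)oxy]-3-methylpentyl}-4,5-dimethyl-8-[(triisopropylsilyl)oxy]nona-6,8-dienal
Product: 18 (2E,6R,7S,8E)-7-{(3R)-5-[(tert-butyldimethylsilyl)oxy]-3-methylpentyl}-2,6,7-trimethyl-10-[(triisopropylsilyl)oxy]undeca-2,8,10-trienal
Conditions: Ph3P=C(CH3)CHO, benzene, 70 °C
Reagents that add atoms: 2-(triphenylphosphoranylidene)propanal, CC(C=O)=P(c1ccccc1)(c1ccccc1)c1ccccc1
Why: Wittig olefination with the stabilised formyl ylide gives the (E)-2-methyl enal (CHO trans to C-6), the geometry that later places the C-18 carbonyl cis to H-5; the temperature is kept low to avoid an uncatalysed cycloaddition.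

Step 13
Reactants: 18 (2E,6R,7S,8E)-7-{(3R)-5-[(tert-butyldimethylsilyl)oxy]-3-methylpentyl}-2,6,7-trimethyl-10-[(triisopropylsilyl)oxy]undeca-2,8,10-trienal
Product: 19 (1S,4aS,5S,6R,8aS)-5-{(3R)-5-[(tert-butyldimethylsilyl)oxy]-3-methylpentyl}-1,5,6-trimethyl-3-[(triisopropylsilyl)oxy]-1,2,4a,5,6,7,8,8a-octahydronaphthalene-1-carbaldehyde
Conditions: (3aR)-1-(2-methylphenyl)-3,3-diphenyltetrahydro-1H,3H-pyrrolo[1,2-c][1,3,2]oxazaborole (20 mol %) + HN(SO2CF3)2 (18 mol %), CH2Cl2 (0.005 M), −78 to −40 °C; Et3N quench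
Reagents that add atoms: none
Why: Catalytic enantioselective intramolecular Diels–Alder reaction forming both rings: the four-carbon tether forces the C-3–C-4 and C-10–C-5 bonds (a "meta" orientation unusual for a 2-silyloxydiene), the (E)-enal geometry fixes CHO cis to H-5, the endo-formyl chair transition state gives the trans ring fusion, and the protonated oxazaborolidine bound to the s-trans 2-methyl enal exposes its C-4 Si/C-5 Re face, which sets 4S,5S against the weak and opposite preference of the C-8/C-9 tether (a mismatched, reagent-controlled case, so the diastereomer ratio will be moderate); C-10 is erased in step 14.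

Step 14
Reactants: 19 (1S,4aS,5S,6R,8aS)-5-{(3R)-5-[(tert-butyldimethylsilyl)oxy]-3-methylpentyl}-1,5,6-trimethyl-3-[(triisopropylsilyl)oxy]-1,2,4a,5,6,7,8,8a-octahydronaphthalene-1-carbaldehyde
Product: 20 (1S,5S,6R,8aS)-5-{(3R)-5-[(tert-butyldimethylsilyl)oxy]-3-methylpentyl}-1,5,6-trimethyl-3-oxo-1,2,3,5,6,7,8,8a-octahydronaphthalene-1-carbaldehyde
Conditions: Pd(OAc)2 (1.2 equiv), DMSO/MeCN, 40 °C
Reagents that add atoms: none
Why: Saegusa–Ito oxidation of the regiodefined silyl enol ether can eliminate only towards C-10 (C-2 is the carbonyl carbon), giving the C-1=C-10 enone from either C-10 epimer under neutral conditions that do not epimerise the γ-centre C-5.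

Step 15
Reactants: 20 (1S,5S,6R,8aS)-5-{(3R)-5-[(tert-butyldimethylsilyl)oxy]-3-methylpentyl}-1,5,6-trimethyl-3-oxo-1,2,3,5,6,7,8,8a-octahydronaphthalene-1-carbaldehyde
Product: 22 methyl (1S,5S,6R,8aS)-5-{(3R)-5-[(tert-butyldimethylsilyl)oxy]-3-methylpentyl}-1,5,6-trimethyl-3-oxo-1,2,3,5,6,7,8,8a-octahydronaphthalene-1-carboxylate, via carboxylic acid 21 (not isolated)
Conditions: NaClO2, NaH2PO4, 2-methylbut-2-ene, t-BuOH/H2O, rt; then Me3SiCHN2, MeOH/toluene, 0 °C
Reagents that add atoms: sodium chlorite, [Na+].[O-]Cl=O; (trimethylsilyl)diazomethane, C[Si](C)(C)C=[N+]=[N-]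
Why: Pinnick oxidation of the non-enolisable neopentyl aldehyde followed by diazoalkane esterification of the hindered acid gives the methyl ester under weakly acidic to neutral conditions that leave C-5 and the enone intact.

Step 16
Reactants: 22 methyl (1S,5S,6R,8aS)-5-{(3R)-5-[(tert-butyldimethylsilyl)oxy]-3-methylpentyl}-1,5,6-trimethyl-3-oxo-1,2,3,5,6,7,8,8a-octahydronaphthalene-1-carboxylate
Product: 23 methyl (1S,5S,6R,8aS)-5-[(3R)-5-hydroxy-3-methylpentyl]-1,5,6-trimethyl-3-oxo-1,2,3,5,6,7,8,8a-octahydronaphthalene-1-carboxylate (CNP0157174.1)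
Conditions: HF·pyridine, pyridine/THF, 0 °C to rt
Reagents that add atoms: none
Why: Fluoride-mediated desilylation under non-basic conditions frees the primary alcohol without epimerising C-5 through the dienolate.

**Compound list**
1 | (R)-citronellol, (3R)-3,7-dimethyloct-6-en-1-ol | CC(C)=CCC[C@@H](C)CCO | starting material
2 | tert-butyl{[(3R)-3,7-dimethyloct-6-en-1-yl]oxy}dimethylsilane | CC(C)=CCC[C@@H](C)CCO[Si](C)(C)C(C)(C)C | intermediate
3 | ozonide of 2, tert-butyl{[(3R)-5-(5,5-dimethyl-1,2,4-trioxolan-3-yl)-3-methylpentyl]oxy}dimethylsilane (both epimers at the trioxolane carbon) | CC1(C)OOC(CC[C@@H](C)CCO[Si](C)(C)C(C)(C)C)O1 | intermediate (not isolated)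
4 | (4R)-6-[(tert-butyldimethylsilyl)oxy]-4-methylhexanal | O=CCC[C@@H](C)CCO[Si](C)(C)C(C)(C)C | intermediate
5 | tert-butyldimethyl{[(3R)-3-methylhept-6-yn-1-yl]oxy}silane | C#CCC[C@@H](C)CCO[Si](C)(C)C(C)(C)C | intermediate
6 | [(1E,5R)-7-{[tert-butyl(dimethyl)silyl]oxy}-2,5-dimethylhept-1-en-1-yl]dimethylalane | C[Al](C)/C=C(\C)CC[C@@H](C)CCO[Si](C)(C)C(C)(C)C | intermediate (not isolated)
7 | lithium butyl[(1E,5R)-7-{[tert-butyl(dimethyl)silyl]oxy}-2,5-dimethylhept-1-en-1-yl]dimethylaluminate | [Li+].CCCC[Al-](C)(C)/C=C(\C)CC[C@@H](C)CCO[Si](C)(C)C(C)(C)C | intermediate (not isolated)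
8 | (2E,6R)-8-[(tert-butyldimethylsilyl)oxy]-3,6-dimethyloct-2-en-1-ol | OC/C=C(\C)CC[C@@H](C)CCO[Si](C)(C)C(C)(C)C | intermediate
9 | (2E,6R)-8-[(tert-butyldimethylsilyl)oxy]-3,6-dimethyloct-2-en-1-yl propanoate | CCC(=O)OC/C=C(\C)CC[C@@H](C)CCO[Si](C)(C)C(C)(C)C | intermediate
10 | Z(O)-boron ketene acetal of 9 (boron held in the (4S,5S)-4,5-diphenyl-1,3-ditosyl-1,3,2-diazaborolidine; methyl cis to O–B) | C/C=C(\OB1N(S(=O)(=O)c2ccc(C)cc2)[C@@H](c2ccccc2)[C@H](c2ccccc2)N1S(=O)(=O)c1ccc(C)cc1)OC/C=C(\C)CC[C@@H](C)CCO[Si](C)(C)C(C)(C)C | intermediate (not isolated)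
11 | (2S,3R,6R)-8-[(tert-butyldimethylsilyl)oxy]-3-ethenyl-2,3,6-trimethyloctanoic acid | OC(=O)[C@@H](C)[C@](C=C)(C)CC[C@@H](C)CCO[Si](C)(C)C(C)(C)C | intermediate
12 | (2S,3R,6R)-8-[(tert-butyldimethylsilyl)oxy]-3-ethenyl-2,3,6-trimethyloctan-1-ol | OC[C@@H](C)[C@](C=C)(C)CC[C@@H](C)CCO[Si](C)(C)C(C)(C)C | intermediate
13 | tert-butyl{[(3R,6R,7S)-6-ethenyl-8-iodo-3,6,7-trimethyloctyl]oxy}dimethylsilane | IC[C@@H](C)[C@](C=C)(C)CC[C@@H](C)CCO[Si](C)(C)C(C)(C)C | intermediate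
14 | (3E,5R,6S)-5-{(3R)-5-[(tert-butyldimethylsilyl)oxy]-3-methylpentyl}-7-iodo-5,6-dimethylhept-3-en-2-one | CC(=O)/C=C/[C@@](C)(CC[C@@H](C)CCO[Si](C)(C)C(C)(C)C)[C@H](C)CI | intermediate
15 | (3E,5R,6S)-5-{(3R)-5-[(tert-butyldimethylsilyl)oxy]-3-methylpentyl}-7-iodo-5,6-dimethyl-2-[(triisopropylsilyl)oxy]hepta-1,3-diene | C=C(O[Si](C(C)C)(C(C)C)C(C)C)/C=C/[C@@](C)(CC[C@@H](C)CCO[Si](C)(C)C(C)(C)C)[C@H](C)CI | intermediate
16 | N-cyclohexyl imine of 17 | C=C(O[Si](C(C)C)(C(C)C)C(C)C)/C=C/[C@@](C)(CC[C@@H](C)CCO[Si](C)(C)C(C)(C)C)[C@H](C)CCC=NC1CCCCC1 | intermediate (not isolated)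
17 | (4R,5S,6E)-5-{(3R)-5-[(tert-butyldimethylsilyl)oxy]-3-methylpentyl}-4,5-dimethyl-8-[(triisopropylsilyl)oxy]nona-6,8-dienal | C=C(O[Si](C(C)C)(C(C)C)C(C)C)/C=C/[C@@](C)(CC[C@@H](C)CCO[Si](C)(C)C(C)(C)C)[C@H](C)CCC=O | intermediate
18 | (2E,6R,7S,8E)-7-{(3R)-5-[(tert-butyldimethylsilyl)oxy]-3-methylpentyl}-2,6,7-trimethyl-10-[(triisopropylsilyl)oxy]undeca-2,8,10-trienal | C=C(O[Si](C(C)C)(C(C)C)C(C)C)/C=C/[C@@](C)(CC[C@@H](C)CCO[Si](C)(C)C(C)(C)C)[C@H](C)CC/C=C(\C)C=O | intermediate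
19 | (1S,4aS,5S,6R,8aS)-5-{(3R)-5-[(tert-butyldimethylsilyl)oxy]-3-methylpentyl}-1,5,6-trimethyl-3-[(triisopropylsilyl)oxy]-1,2,4a,5,6,7,8,8a-octahydronaphthalene-1-carbaldehyde (trans-fused) | O=C[C@@]1(C)CC(O[Si](C(C)C)(C(C)C)C(C)C)=C[C@@H]2[C@@H]1CC[C@@H](C)[C@]2(C)CC[C@@H](C)CCO[Si](C)(C)C(C)(C)C | intermediate
20 | (1S,5S,6R,8aS)-5-{(3R)-5-[(tert-butyldimethylsilyl)oxy]-3-methylpentyl}-1,5,6-trimethyl-3-oxo-1,2,3,5,6,7,8,8a-octahydronaphthalene-1-carbaldehyde | O=C[C@@]1(C)CC(=O)C=C2[C@@H]1CC[C@@H](C)[C@]2(C)CC[C@@H](C)CCO[Si](C)(C)C(C)(C)C | intermediate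
21 | (1S,5S,6R,8aS)-5-{(3R)-5-[(tert-butyldimethylsilyl)oxy]-3-methylpentyl}-1,5,6-trimethyl-3-oxo-1,2,3,5,6,7,8,8a-octahydronaphthalene-1-carboxylic acid | OC(=O)[C@@]1(C)CC(=O)C=C2[C@@H]1CC[C@@H](C)[C@]2(C)CC[C@@H](C)CCO[Si](C)(C)C(C)(C)C | intermediate (not isolated)
22 | methyl (1S,5S,6R,8aS)-5-{(3R)-5-[(tert-butyldimethylsilyl)oxy]-3-methylpentyl}-1,5,6-trimethyl-3-oxo-1,2,3,5,6,7,8,8a-octahydronaphthalene-1-carboxylate | COC(=O)[C@@]1(C)CC(=O)C=C2[C@@H]1CC[C@@H](C)[C@]2(C)CC[C@@H](C)CCO[Si](C)(C)C(C)(C)C | intermediate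
23 | methyl (1S,5S,6R,8aS)-5-[(3R)-5-hydroxy-3-methylpentyl]-1,5,6-trimethyl-3-oxo-1,2,3,5,6,7,8,8a-octahydronaphthalene-1-carboxylate | COC(=O)[C@@]1(C)CC(=O)C=C2[C@@H]1CC[C@@H](C)[C@]2(C)CC[C@@H](C)CCO | target

**Step count**
Total steps: 16. Longest linear sequence: 16 (fully linear from (R)-citronellol).

**Steps most likely to fail, with fallbacks**

Step 13 (catalysed ring-forming cycloaddition: acid-sensitive diene, forced regiochemistry, catalyst working against the tether bias). The fallback sets out from 17 and returns at 22. Aldehyde 17 is olefinated under Still–Gennari conditions (methyl 2-[bis(2,2,2-trifluoroethoxy)phosphoryl]propanoate, KN(SiMe3)2, 18-crown-6, THF, −78 °C) to methyl (2Z,6R,7S,8E)-7-{(3R)-5-[(tert-butyldimethylsilyl)oxy]-3-methylpentyl}-2,6,7-trimethyl-10-[(triisopropylsilyl)oxy]undeca-2,8,10-trienoate F1. Heating (toluene, BHT, 170 °C, sealed tube) gives an uncatalysed intramolecular Diels–Alder reaction. It should run through the tether chair with the C-8 methyl equatorial; with the Z ester this places CO2Me correctly at C-4 but H-5 on the wrong face, giving the cis-fused silyl enol ether methyl (1S,4aS,5S,6R,8aR)-5-{(3R)-5-[(tert-butyldimethylsilyl)oxy]-3-methylpentyl}-1,5,6-trimethyl-3-[(triisopropylsilyl)oxy]-1,2,4a,5,6,7,8,8a-octahydronaphthalene-1-carboxylate F2. Pd(OAc)2 (DMSO/MeCN, 40 °C) gives the 5-epi enone, methyl (1S,5S,6R,8aR)-5-{(3R)-5-[(tert-butyldimethylsilyl)oxy]-3-methylpentyl}-1,5,6-trimethyl-3-oxo-1,2,3,5,6,7,8,8a-octahydronaphthalene-1-carboxylate F3. Because H-5 is γ to the enone, DBU (toluene, 60 °C) equilibrates C-5 through the dienolate; the two epimers are estimated to be close in energy, so roughly half is 22, which is separated while F3 is recycled. Step 16 then follows.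

Step 9 (cross-metathesis at a vinyl group on a quaternary carbon). The fallback sets out from 13 and returns at 14. Ozonolysis of the vinyl group (O3, CH2Cl2, −78 °C; Me2S) gives (2S,3S)-2-{(3R)-5-[(tert-butyldimethylsilyl)oxy]-3-methylpentyl}-4-iodo-2,3-dimethylbutanal F4, and Wittig olefination with 1-(triphenylphosphoranylidene)propan-2-one (toluene, 90 °C) gives the (E)-enone 14.

Step 6 (reagent-controlled Claisen rearrangement forming the quaternary centre). The fallback sets out from 5 and returns at 14; it replaces reagent control by chirality transfer from a carbinol centre. Carboalumination of 5 (Me3Al, Cp2ZrCl2) and acylation of the alkenylalane with acetyl chloride (Pd(PPh3)4 cat.) give (3E,7R)-9-[(tert-butyldimethylsilyl)oxy]-4,7-dimethylnon-3-en-2-one F5. Reduction with BH3·SMe2 and (3aR)-1-methyl-3,3-diphenyltetrahydro-1H,3H-pyrrolo[1,2-c][1,3,2]oxazaborole (10 mol %) gives (2S,3E,7R)-9-[(tert-butyldimethylsilyl)oxy]-4,7-dimethylnon-3-en-2-ol F6, which is acylated (EtCOCl, pyridine) to (2S,3E,7R)-9-[(tert-butyldimethylsilyl)oxy]-4,7-dimethylnon-3-en-2-yl propanoate F7. Ireland–Claisen rearrangement (LiN(i-Pr)2, Me3SiCl, THF/DMPU, −78 °C to rt; Z(O)-enolate, chair with the carbinol methyl equatorial) gives (2S,3R,6R)-8-[(tert-butyldimethylsilyl)oxy]-2,3,6-trimethyl-3-[(1E)-prop-1-en-1-yl]octanoic acid F8. LiAlH4 gives (2S,3R,6R)-8-[(tert-butyldimethylsilyl)oxy]-2,3,6-trimethyl-3-[(1E)-prop-1-en-1-yl]octan-1-ol F9, and I2/PPh3/imidazole gives tert-butyl{[(3R,6R,7S)-8-iodo-3,6,7-trimethyl-6-[(1E)-prop-1-en-1-yl]octyl]oxy}dimethylsilane F10. Ozonolysis of the propenyl group gives the aldehyde F4 of the preceding fallback, and the same Wittig olefination leads to 14.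

**Further compounds**
F1 | step 13 | methyl (2Z,6R,7S,8E)-7-{(3R)-5-[(tert-butyldimethylsilyl)oxy]-3-methylpentyl}-2,6,7-trimethyl-10-[(triisopropylsilyl)oxy]undeca-2,8,10-trienoate | C=C(O[Si](C(C)C)(C(C)C)C(C)C)/C=C/[C@@](C)(CC[C@@H](C)CCO[Si](C)(C)C(C)(C)C)[C@H](C)CC/C=C(/C)C(=O)OC
F2 | step 13 | methyl (1S,4aS,5S,6R,8aR)-5-{(3R)-5-[(tert-butyldimethylsilyl)oxy]-3-methylpentyl}-1,5,6-trimethyl-3-[(triisopropylsilyl)oxy]-1,2,4a,5,6,7,8,8a-octahydronaphthalene-1-carboxylate | COC(=O)[C@@]1(C)CC(O[Si](C(C)C)(C(C)C)C(C)C)=C[C@@H]2[C@H]1CC[C@@H](C)[C@]2(C)CC[C@@H](C)CCO[Si](C)(C)C(C)(C)C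
F3 | step 13 | methyl (1S,5S,6R,8aR)-5-{(3R)-5-[(tert-butyldimethylsilyl)oxy]-3-methylpentyl}-1,5,6-trimethyl-3-oxo-1,2,3,5,6,7,8,8a-octahydronaphthalene-1-carboxylate | COC(=O)[C@@]1(C)CC(=O)C=C2[C@H]1CC[C@@H](C)[C@]2(C)CC[C@@H](C)CCO[Si](C)(C)C(C)(C)C
F4 | step 9 | (2S,3S)-2-{(3R)-5-[(tert-butyldimethylsilyl)oxy]-3-methylpentyl}-4-iodo-2,3-dimethylbutanal | O=C[C@@](C)(CC[C@@H](C)CCO[Si](C)(C)C(C)(C)C)[C@H](C)CI
F5 | step 6 | (3E,7R)-9-[(tert-butyldimethylsilyl)oxy]-4,7-dimethylnon-3-en-2-one | CC(=O)/C=C(\C)CC[C@@H](C)CCO[Si](C)(C)C(C)(C)C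
F6 | step 6 | (2S,3E,7R)-9-[(tert-butyldimethylsilyl)oxy]-4,7-dimethylnon-3-en-2-ol | C[C@H](O)/C=C(\C)CC[C@@H](C)CCO[Si](C)(C)C(C)(C)C
F7 | step 6 | (2S,3E,7R)-9-[(tert-butyldimethylsilyl)oxy]-4,7-dimethylnon-3-en-2-yl propanoate | CCC(=O)O[C@@H](C)/C=C(\C)CC[C@@H](C)CCO[Si](C)(C)C(C)(C)C
F8 | step 6 | (2S,3R,6R)-8-[(tert-butyldimethylsilyl)oxy]-2,3,6-trimethyl-3-[(1E)-prop-1-en-1-yl]octanoic acid | OC(=O)[C@@H](C)[C@](/C=C/C)(C)CC[C@@H](C)CCO[Si](C)(C)C(C)(C)C
F9 | step 6 | (2S,3R,6R)-8-[(tert-butyldimethylsilyl)oxy]-2,3,6-trimethyl-3-[(1E)-prop-1-en-1-yl]octan-1-ol | OC[C@@H](C)[C@](/C=C/C)(C)CC[C@@H](C)CCO[Si](C)(C)C(C)(C)C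
F10 | step 6 | tert-butyl{[(3R,6R,7S)-8-iodo-3,6,7-trimethyl-6-[(1E)-prop-1-en-1-yl]octyl]oxy}dimethylsilane | IC[C@@H](C)[C@](/C=C/C)(C)CC[C@@H](C)CCO[Si](C)(C)C(C)(C)C
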